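The route rests on cutting the ring B arm at C7–O. The C7(OH, ring A)–C8(H, ring B)–C9H2–O9 array is a 1,3-diol, so a hydrosilane hung on O9 can hand Si to C7 and H to C8 across one face of a C7=C8 alkene. One rhodium-catalysed cyclisation of the diphenylhydrosilyl ether of an (E)-2,3-diarylallyl alcohol (rings A and B cis) closes an oxasilolane, makes C7–Si and sets both arm stereocentres. Oxidation then gives the anti 7S,8S diol. The ring C arm is the syn 7'S,8'R diastereomer and comes from an Evans aldol. The aryl bromide opens a cyclopropane-fused lactone, and enolate benzylation completes the (3S,4S) core.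

Key step: step 8

Labels: ring A, C7, C8 and C9 form the arm on ring B (benzyl at lactone C4). Ring D, C7', C8' and C9' form the arm on ring C (benzyl at lactone C3). The lactone atoms are O1, C2 (C=O), C3, C4 and C5 (CH2O).

Stereochemical reading of the target: 7S,8S (anti); 7'S,8'R (syn, so C8' is opposite to C8); 3S,4S (trans lactone). The two arms therefore need different chemistry.

Assumption: the ligand enantiomer is the one that delivers the 3S,4S oxasilolane. The sense of induction on this trisubstituted alkene cannot be derived with certainty from simpler 3-arylallyl ethers, so a trial run is used to show which face is addressed.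

Step 1
Reactants: 1 5-bromo-2-hydroxy-3-methoxybenzaldehyde
Product: 2 2-(benzyloxy)-5-bromo-3-methoxybenzaldehyde
Conditions: BnBr, K2CO3, DMF, 25 to 50 °C
Reagents that add atoms: benzyl bromide, BrCc1ccccc1
Why: Williamson etherification masks the acidic phenol as a benzyl ether that should tolerate every later base, hydride and organometallic reagent and is removed only in the last step.

Step 2
Reactants: 2 2-(benzyloxy)-5-bromo-3-methoxybenzaldehyde
Product: 4 2-[2-(benzyloxy)-5-bromo-3-methoxyphenyl]acetonitrile, via vinylformamide 3 (not isolated)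
Conditions: TosMIC, KOt-Bu, DME, −40 °C; then MeOH, reflux
Reagents that add atoms: tosylmethyl isocyanide (TosMIC), Cc1ccc(cc1)S(=O)(=O)C[N+]#[C-]
Why: In the van Leusen reductive cyanation the TosMIC anion adds to the aldehyde, the oxazoline opens to the vinylformamide, and hot methanol strips formyl and sulfinate to leave the one-carbon-longer nitrile, the cold first stage holding back oxazole formation.

Step 3
Reactants: 4 2-[2-(benzyloxy)-5-bromo-3-methoxyphenyl]acetonitrile
Product: 5 2-[2-(benzyloxy)-5-bromo-3-methoxyphenyl]acetic acid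
Conditions: KOH, EtOH/H2O, reflux; then aq. HCl to pH 2
Reagents that add atoms: water, O; potassium hydroxide, [K+].[OH-]
Why: Alkaline nitrile hydrolysis gives the acid that feeds both arms, and the aryl bromide and both ethers are inert to it.

Step 4
Reactants: 5 2-[2-(benzyloxy)-5-bromo-3-methoxyphenyl]acetic acid; 6 4-(benzyloxy)-3-methoxybenzaldehyde (O-benzylvanillin)
Product: 7 (E)-2-[2-(benzyloxy)-5-bromo-3-methoxyphenyl]-3-[4-(benzyloxy)-3-methoxyphenyl]acrylic acid (aryl groups cis)
Conditions: Ac2O, Et3N, 110 °C; then H2O, 60 °C; crystallisation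
Reagents that add atoms: none
Why: The Perkin condensation of an arylacetic acid with an aromatic aldehyde characteristically gives the (E)-acid with carboxyl trans to the C7 aryl group, and crystallisation should remove any geometric isomer.

Step 5
Reactants: 7 (E)-diarylacrylic acid
Product: 8 methyl (E)-2-[2-(benzyloxy)-5-bromo-3-methoxyphenyl]-3-[4-(benzyloxy)-3-methoxyphenyl]acrylate
Conditions: MeI, K2CO3, DMF, 25 °C
Reagents that add atoms: iodomethane, CI
Why: SN2 O-alkylation of the carboxylate is insensitive to crowding at the acyl carbon and leaves the alkene geometry untouched.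

Step 6
Reactants: 8 methyl (E)-diarylacrylate
Product: 9 (E)-2-[2-(benzyloxy)-5-bromo-3-methoxyphenyl]-3-[4-(benzyloxy)-3-methoxyphenyl]prop-2-en-1-ol
Conditions: i-Bu2AlH (2.5 equiv), CH2Cl2, −78 to 0 °C; aq. potassium sodium tartrate
Reagents that add atoms: none
Why: 1,2-Reduction of an enoate with i-Bu2AlH gives the allylic alcohol without conjugate reduction, isomerisation or loss of bromine.

Step 7
Reactants: 9 (E)-2,3-diarylallyl alcohol; 10 chlorodiphenylsilane
Product: 11 (E)-2,3-diarylallyl diphenylhydrosilyl ether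
Conditions: Et3N, DMAP (cat.), CH2Cl2, 0 °C; filtration under argon, used without chromatography
Reagents that add atoms: none
Why: Substitution at silicon by the primary alcohol (O-silylation) places the Si–H group on O9, three atoms from C7.

Step 8
Reactants: 11 (E)-2,3-diarylallyl diphenylhydrosilyl ether
Product: 12 (3S,4S)-4-[2-(benzyloxy)-5-bromo-3-methoxyphenyl]-3-[4-(benzyloxy)-3-methoxyphenyl]-2,2-diphenyl-1-oxa-2-silacyclopentane (aryl groups trans)
Conditions: [Rh(chiraphos)(acetone)2]BF4 (2–5 mol %, from [Rh(chiraphos)(nbd)]BF4 and H2; ligand enantiomer chosen for the 3S,4S oxasilolane), acetone, 25 °C, argon, light excluded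
Reagents that add atoms: none
Why: Oxidative addition of Si–H to the cationic monovalent rhodium centre gives a trivalent silyl hydride to which the tethered C7=C8 bond binds; migratory insertion and reductive elimination then put Si on C7 and H on C8 from the same face. The closest known reaction type is the enantioselective intramolecular hydrosilylation of hydrosilyl ethers of 3-arylallyl alcohols with cationic rhodium bisphosphine catalysts. The one new ring closes 5-endo-trig, since bonding of silicon to the proximal C8 would require a strained four-membered oxasiletane. The relative configuration of C7 and C8 follows from suprafacial addition to the geometrically pure (E)-alkene, which turns cis aryl groups on the alkene into trans aryl groups on the ring, and the absolute configuration follows from the C2-symmetric bisphosphine, which should let only one alkene face bind productively. The step needs regioselectivity, an alkene geometry that holds until addition, and tolerance of the aryl bromide: the short O9 tether fixes the first, the absence of hydrogen on C8 means a reversible hydride insertion at C8 can only revert to the same alkene, and aryl bromides are not expected to add to this cationic catalyst at room temperature.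

Step 9
Reactants: 12 trans-oxasilolane
Product: 13 (1S,2S)-2-[2-(benzyloxy)-5-bromo-3-methoxyphenyl]-1-[4-(benzyloxy)-3-methoxyphenyl]propane-1,3-diol
Conditions: 30% H2O2, KF, KHCO3, THF/MeOH, 25 to 40 °C
Reagents that add atoms: hydrogen peroxide, OO
Why: In the Tamao–Fleming oxidation the fluoride-activated alkoxysilane takes up hydroperoxide and C7 migrates from Si to O with retention, so C7–Si becomes C7–OH (7S) and the tether falls away from O9.

Step 10
Reactants: 13 anti (1S,2S)-diol
Product: 14 (4S,5S)-4-[4-(benzyloxy)-3-methoxyphenyl]-5-[2-(benzyloxy)-5-bromo-3-methoxyphenyl]-2,2-dimethyl-1,3-dioxane (trans)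
Conditions: Me2C(OMe)2, PPTS (cat.), CH2Cl2, 25 °C
Reagents that add atoms: 2,2-dimethoxypropane, COC(C)(C)OC
Why: Mild acid-catalysed transketalisation ties both hydroxyls into a diequatorial dioxane that tolerates organolithium chemistry and also allows the relative configuration to be checked.

Step 11
Reactants: 15 (S)-epichlorohydrin; 16 diethyl malonate
Product: 17 ethyl (1R,5S)-2-oxo-3-oxabicyclo[3.1.0]hexane-1-carboxylate
Conditions: NaOEt (1 equiv), EtOH, reflux
Reagents that add atoms: none
Why: In this malonate cascade the anion opens the epoxide at CH2, the alkoxide re-forms an epoxide with loss of chloride, 3-exo-tet attack inverts the stereocentre to close the cyclopropane, and the freed alkoxide lactonises, so C5 (and through the cis fusion C1) comes from the chiral pool.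

Step 12
Reactants: 14 trans-dioxane aryl bromide; 17 bicyclic cyclopropane lactone
Product: 20 ethyl (4S)-4-{4-(benzyloxy)-3-[(4S,5S)-4-(4-(benzyloxy)-3-methoxyphenyl)-2,2-dimethyl-1,3-dioxan-5-yl]-5-methoxybenzyl}-2-oxotetrahydrofuran-3-carboxylate (C3 epimers), via aryllithium 18 (not isolated), via arylmagnesium bromide 19 (not isolated)
Conditions: n-BuLi, THF, −78 °C; MgBr2·OEt2, −78 to −30 °C; CuBr·SMe2 (20 mol %), 17 (1.5 equiv), −30 to 0 °C; aq. NH4Cl
Reagents that add atoms: none
Why: Bromine–lithium exchange, transmetalation and copper-catalysed homoconjugate addition of the aryl Grignard reagent to the doubly activated cyclopropane at its unsubstituted CH2 make the ring B–CH2 bond without touching the adjacent stereocentre, which becomes lactone C4 (S), while the labile C3 centre is erased in step 13.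

Step 13
Reactants: 20 lactone ester
Product: 21 (4S)-4-{4-(benzyloxy)-3-[(4S,5S)-4-(4-(benzyloxy)-3-methoxyphenyl)-2,2-dimethyl-1,3-dioxan-5-yl]-5-methoxybenzyl}dihydrofuran-2(3H)-one
Conditions: LiCl, DMSO/H2O, 130–140 °C
Reagents that add atoms: none
Why: Krapcho de-ethoxycarbonylation removes the activating ester under neutral conditions that should spare the ketal of a saturated ketone, the benzyl ethers and C4.

Step 14
Reactants: 5 2-[2-(benzyloxy)-5-bromo-3-methoxyphenyl]acetic acid; 22 (S)-4-benzyloxazolidin-2-one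
Product: 24 (S)-4-benzyl-3-{2-[2-(benzyloxy)-5-bromo-3-methoxyphenyl]acetyl}oxazolidin-2-one, via mixed pivalic anhydride 23 (not isolated)
Conditions: t-BuCOCl, Et3N, THF, −20 °C; then 22, LiCl, 25 °C
Reagents that add atoms: none
Why: N-Acylation of the auxiliary through the mixed anhydride with LiCl activation avoids strong base and goes at the less hindered arylacetyl carbonyl.

Step 15
Reactants: 24 arylacetyl imide; 6 4-(benzyloxy)-3-methoxybenzaldehyde
Product: 26 (4S)-4-benzyl-3-{(2S,3S)-2-[2-(benzyloxy)-5-bromo-3-methoxyphenyl]-3-[4-(benzyloxy)-3-methoxyphenyl]-3-hydroxypropanoyl}oxazolidin-2-one (syn), via boron enolate 25 (not isolated)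
Conditions: n-Bu2BOTf, Et3N, CH2Cl2, −78 to 0 °C; 6, −78 to 0 °C; pH 7 buffer, MeOH, 30% H2O2, 0 °C
Reagents that add atoms: none
Why: In the Evans syn aldol the (Z)-boron enolate reacts through a chair Zimmerman–Traxler transition state on the face left open by the auxiliary benzyl group, which sets C8' and C7' together as the 2S,3S syn pair.

Step 16
Reactants: 26 syn aldol imide
Product: 27 (1S,2R)-2-[2-(benzyloxy)-5-bromo-3-methoxyphenyl]-1-[4-(benzyloxy)-3-methoxyphenyl]propane-1,3-diol
Conditions: LiBH4, MeOH (1 equiv), THF, 0 °C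
Reagents that add atoms: none
Why: Reductive cleavage of the imide with LiBH4 at low temperature frees C9'H2OH and the auxiliary faster than retro-aldol, the C8' descriptor changing to R only because the priorities change.

Step 17
Reactants: 27 syn (1S,2R)-diol
Product: 28 (4S,5R)-4-[4-(benzyloxy)-3-methoxyphenyl]-5-[2-(benzyloxy)-5-bromo-3-methoxyphenyl]-2,2-dimethyl-1,3-dioxane (cis)
Conditions: Me2C(OMe)2, PPTS (cat.), CH2Cl2, 25 °C
Reagents that add atoms: 2,2-dimethoxypropane, COC(C)(C)OC
Why: The same transketalisation gives the cis dioxane, in which an axial aryl group at C5 faces only ring oxygens and is easily accommodated.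

Step 18
Reactants: 28 cis-dioxane aryl bromide
Product: 31 {4-(benzyloxy)-3-[(4S,5R)-4-(4-(benzyloxy)-3-methoxyphenyl)-2,2-dimethyl-1,3-dioxan-5-yl]-5-methoxyphenyl}methanol, via aryllithium 29 (not isolated), via aldehyde 30 (not isolated)
Conditions: n-BuLi, THF, −78 °C; DMF, −78 to 0 °C; then MeOH, NaBH4, 0 °C
Reagents that add atoms: N,N-dimethylformamide, CN(C)C=O
Why: Bromine–lithium exchange, formylation with DMF and borohydride reduction in the same flask install the benzylic carbon of ring C by three routine reactions.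

Step 19
Reactants: 31 ring C benzyl alcohol
Product: 32 (4S,5R)-5-[2-(benzyloxy)-5-(bromomethyl)-3-methoxyphenyl]-4-[4-(benzyloxy)-3-methoxyphenyl]-2,2-dimethyl-1,3-dioxane
Conditions: CBr4, PPh3, CH2Cl2, 0 °C; used at once
Reagents that add atoms: tetrabromomethane, BrC(Br)(Br)Br
Why: The Appel reaction converts the primary benzylic alcohol into the bromide under neutral conditions that do not endanger the ketal.

Step 20
Reactants: 21 (4S)-benzyl lactone; 32 ring C benzyl bromide
Product: 34 (3S,4S)-dibenzylbutyrolactone carrying both arms as acetonides plus four phenolic benzyl ethers, via lithium enolate 33 (not isolated)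
Conditions: LiN(SiMe3)2, THF, −78 °C; 32, DMPU, −78 to −20 °C
Reagents that add atoms: none
Why: In this lactone enolate alkylation, the standard closure of dibenzylbutyrolactone lignans, the bromide approaches anti to the C4 substituent, so C3 is set S and trans under substrate control.

Step 21
Reactants: 34 fully protected lactone
Product: 35 tetra-O-benzyl ether of the target (both 1,3-diols free)
Conditions: AcOH/H2O/THF (3:1:1), 35 °C
Reagents that add atoms: none
Why: Ketal hydrolysis in weak acid goes through the oxocarbenium ion at the isopropylidene carbon, so the C7–O and C7'–O bonds stay intact, and the still-benzylated oxygens of rings B and C cannot close dihydrobenzofurans.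

Step 22
Reactants: 35 tetra-O-benzyl ether
Product: 36 target CNP0113972.1
Conditions: H2 (1 atm), 10% Pd/C, EtOAc/EtOH, 25 °C, stopped at the calculated uptake
Reagents that add atoms: none
Why: Hydrogenolysis of aryl benzyl ethers in a neutral medium is faster than cleavage of secondary benzylic alcohols, and ending without acid or base protects the labile p-hydroxybenzyl alcohols and the lactone.

Compound list
1 | 5-bromo-2-hydroxy-3-methoxybenzaldehyde | COc1cc(Br)cc(C=O)c1O | starting material
2 | 2-(benzyloxy)-5-bromo-3-methoxybenzaldehyde | COc1cc(Br)cc(C=O)c1OCc1ccccc1 | intermediate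
3 | N-{2-[2-(benzyloxy)-5-bromo-3-methoxyphenyl]-1-tosylvinyl}formamide (geometry irrelevant, not isolated) | COc1cc(Br)cc(C=C(NC=O)S(=O)(=O)c2ccc(C)cc2)c1OCc1ccccc1 | intermediate
4 | 2-[2-(benzyloxy)-5-bromo-3-methoxyphenyl]acetonitrile | COc1cc(Br)cc(CC#N)c1OCc1ccccc1 | intermediate
5 | 2-[2-(benzyloxy)-5-bromo-3-methoxyphenyl]acetic acid | COc1cc(Br)cc(CC(=O)O)c1OCc1ccccc1 | intermediate
6 | 4-(benzyloxy)-3-methoxybenzaldehyde | COc1cc(C=O)ccc1OCc1ccccc1 | starting material
7 | (E)-2-[2-(benzyloxy)-5-bromo-3-methoxyphenyl]-3-[4-(benzyloxy)-3-methoxyphenyl]acrylic acid | COc1cc(/C=C(/C(=O)O)c2cc(Br)cc(OC)c2OCc2ccccc2)ccc1OCc1ccccc1 | intermediate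
8 | methyl ester of 7 | COc1cc(/C=C(/C(=O)OC)c2cc(Br)cc(OC)c2OCc2ccccc2)ccc1OCc1ccccc1 | intermediate
9 | (E)-2-[2-(benzyloxy)-5-bromo-3-methoxyphenyl]-3-[4-(benzyloxy)-3-methoxyphenyl]prop-2-en-1-ol | COc1cc(/C=C(/CO)c2cc(Br)cc(OC)c2OCc2ccccc2)ccc1OCc1ccccc1 | intermediate
10 | chlorodiphenylsilane | Cl[SiH](c1ccccc1)c1ccccc1 | starting material
11 | diphenylhydrosilyl ether of 9 (E, aryl groups cis) | COc1cc(/C=C(/CO[SiH](c5ccccc5)c6ccccc6)c2cc(Br)cc(OC)c2OCc7ccccc7)ccc1OCc8ccccc8 | intermediate
12 | (3S,4S)-trans-3,4-diaryl-2,2-diphenyl-1-oxa-2-silacyclopentane | COc1cc([C@H]5[Si](c6ccccc6)(c7ccccc7)OC[C@@H]5c2cc(Br)cc(OC)c2OCc8ccccc8)ccc1OCc9ccccc9 | intermediate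
13 | (1S,2S)-2-[2-(benzyloxy)-5-bromo-3-methoxyphenyl]-1-[4-(benzyloxy)-3-methoxyphenyl]propane-1,3-diol | COc1cc([C@@H](O)[C@H](CO)c2cc(Br)cc(OC)c2OCc2ccccc2)ccc1OCc1ccccc1 | intermediate
14 | (4S,5S)-trans acetonide of 13 | COc1cc([C@H]2OC(C)(C)OC[C@@H]2c2cc(Br)cc(OC)c2OCc2ccccc2)ccc1OCc1ccccc1 | intermediate
15 | (S)-epichlorohydrin | ClC[C@@H]1CO1 | starting material
16 | diethyl malonate | CCOC(=O)CC(=O)OCC | starting material
17 | ethyl (1R,5S)-2-oxo-3-oxabicyclo[3.1.0]hexane-1-carboxylate | CCOC(=O)[C@@]12C[C@@H]1COC2=O | intermediate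
18 | aryllithium from 14 (not isolated) | COc1cc([C@H]2OC(C)(C)OC[C@@H]2c2cc([Li])cc(OC)c2OCc2ccccc2)ccc1OCc1ccccc1 | intermediate
19 | arylmagnesium bromide from 14 (not isolated) | COc1cc([C@H]2OC(C)(C)OC[C@@H]2c2cc([Mg]Br)cc(OC)c2OCc2ccccc2)ccc1OCc1ccccc1 | intermediate
20 | ethyl (4S)-4-(ring B benzyl)-2-oxotetrahydrofuran-3-carboxylate, C3 epimers | COc1cc([C@H]2OC(C)(C)OC[C@@H]2c2cc(C[C@@H]3COC(=O)C3C(=O)OCC)cc(OC)c2OCc2ccccc2)ccc1OCc1ccccc1 | intermediate
21 | (4S)-4-(ring B benzyl)dihydrofuran-2(3H)-one | COc1cc([C@H]2OC(C)(C)OC[C@@H]2c2cc(C[C@@H]3COC(=O)C3)cc(OC)c2OCc2ccccc2)ccc1OCc1ccccc1 | intermediate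
22 | (S)-4-benzyloxazolidin-2-one | O=C1OC[C@H](Cc2ccccc2)N1 | starting material
23 | mixed pivalic anhydride of 5 (not isolated) | COc1cc(Br)cc(CC(=O)OC(=O)C(C)(C)C)c1OCc1ccccc1 | intermediate
24 | (S)-4-benzyl-3-{2-[2-(benzyloxy)-5-bromo-3-methoxyphenyl]acetyl}oxazolidin-2-one | COc1cc(Br)cc(CC(=O)N2[C@@H](Cc3ccccc3)COC2=O)c1OCc1ccccc1 | intermediate
25 | (Z)-dibutylboron enolate of 24 (not isolated) | CCCCB(CCCC)O/C(=C\c1cc(Br)cc(OC)c1OCc1ccccc1)N1[C@@H](Cc2ccccc2)COC1=O | intermediate
26 | (2S,3S)-syn aldol imide | COc1cc(Br)cc([C@H](C(=O)N2[C@@H](Cc3ccccc3)COC2=O)[C@H](O)c2ccc(OCc3ccccc3)c(OC)c2)c1OCc1ccccc1 | intermediate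
27 | (1S,2R)-2-[2-(benzyloxy)-5-bromo-3-methoxyphenyl]-1-[4-(benzyloxy)-3-methoxyphenyl]propane-1,3-diol | COc1cc(Br)cc([C@H](CO)[C@H](O)c2ccc(OCc3ccccc3)c(OC)c2)c1OCc1ccccc1 | intermediate
28 | (4S,5R)-cis acetonide of 27 | COc1cc(Br)cc([C@@H]2COC(C)(C)O[C@@H]2c2ccc(OCc3ccccc3)c(OC)c2)c1OCc1ccccc1 | intermediate
29 | aryllithium from 28 (not isolated) | COc1cc([Li])cc([C@@H]2COC(C)(C)O[C@@H]2c2ccc(OCc3ccccc3)c(OC)c2)c1OCc1ccccc1 | intermediate
30 | ring C benzaldehyde (not isolated) | COc1cc(C=O)cc([C@@H]2COC(C)(C)O[C@@H]2c2ccc(OCc3ccccc3)c(OC)c2)c1OCc1ccccc1 | intermediate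
31 | ring C benzyl alcohol | COc1cc(CO)cc([C@@H]2COC(C)(C)O[C@@H]2c2ccc(OCc3ccccc3)c(OC)c2)c1OCc1ccccc1 | intermediate
32 | ring C benzyl bromide | COc1cc(CBr)cc([C@@H]2COC(C)(C)O[C@@H]2c2ccc(OCc3ccccc3)c(OC)c2)c1OCc1ccccc1 | intermediate
33 | lithium enolate of 21 (not isolated) | COc1cc([C@H]2OC(C)(C)OC[C@@H]2c2cc(C[C@@H]3COC(O[Li])=C3)cc(OC)c2OCc2ccccc2)ccc1OCc1ccccc1 | intermediate
34 | (3S,4S)-lactone, bis-acetonide, tetrabenzyl ether | COc1cc([C@H]2OC(C)(C)OC[C@@H]2c2cc(C[C@@H]3COC(=O)[C@H]3Cc3cc(OC)c(OCc4ccccc4)c([C@@H]4COC(C)(C)O[C@@H]4c4ccc(OCc5ccccc5)c(OC)c4)c3)cc(OC)c2OCc2ccccc2)ccc1OCc1ccccc1 | intermediate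
35 | tetra-O-benzyl ether of the target | COc1cc([C@@H](O)[C@H](CO)c2cc(C[C@@H]3COC(=O)[C@H]3Cc3cc(OC)c(OCc4ccccc4)c([C@H](CO)[C@H](O)c4ccc(OCc5ccccc5)c(OC)c4)c3)cc(OC)c2OCc2ccccc2)ccc1OCc1ccccc1 | intermediate
36 | CNP0113972.1, (3S,4S)-lactone with the 7S,8S arm on ring B and the 7'S,8'R arm on ring C | COc1cc([C@@H](O)[C@H](CO)c2cc(C[C@@H]3COC(=O)[C@H]3Cc3cc(OC)c(O)c([C@H](CO)[C@H](O)c4ccc(O)c(OC)c4)c3)cc(OC)c2O)ccc1O | target

Total steps: 22. Longest linear sequence: 15 steps (1–10, 12, 13, 20–22).

Steps most likely to fail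

1. Step 8.
- **What may go wrong:** Turnover may be slow at the crowded trisubstituted alkene. The double bond may isomerise or migrate towards C9 through reversible hydride insertion. Facial selectivity may be poor.
- **Fallback:** It sets out from imide 24 and aldehyde 6 and comes back at diol 13, bypassing steps 4 to 9. It replaces hydrosilylation by aldol chemistry.
- **Aldol:** MgCl2 (cat.), Et3N and Me3SiCl in EtOAc form the chelated magnesium enolate. This enolate exposes the face opposite to the one used by the boron enolate, and with the non-enolisable aromatic aldehyde it should give the silylated (2R,3S)-anti aldol F1.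
- **Return to the route:** CF3CO2H in MeOH frees the anti aldol F2, and LiBH4 in THF at 0 °C reduces it to 13.

2. Step 12.
- **What may go wrong:** Halogen–metal exchange may be incomplete, the aryl metal may be protonated, or it may attack the ester or lactone carbonyl instead of opening the cyclopropane.
- **Fallback:** It sets out from bromide 14 and comes back at lactone 21, bypassing step 13. It builds the C4 centre by asymmetric hydrogenation.
- **Carbon framework:** n-BuLi then DMF gives the ring B aldehyde F3. Stobbe condensation with dimethyl succinate (KOt-Bu, t-BuOH) gives the (E)-benzylidenesuccinate half-ester F4.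
- **Stereocentre and ring:** H2 with [Rh(cod)(Et-DuPhos)]BF4, using the ligand enantiomer that leads to the S acid, gives the (S)-benzylsuccinate half-ester F5. Reduction of the ester in the potassium carboxylate with Ca(BH4)2 (CaCl2 and NaBH4, EtOH), followed by acidification with citric acid, closes 21.

3. Step 20.
- **What may go wrong:** Proton transfer between enolate and product may cause incomplete conversion or double alkylation. The electron-rich benzyl bromide may also decay before it is consumed.
- **Fallback:** It sets out from lactone ester 20 and bromide 32 and comes back at 34, making step 13 unnecessary. It uses the stabilised malonate-type enolate.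
- **Sequence:** K2CO3 in DMF at 25 °C should alkylate anti to the C4 substituent to give the quaternary lactone ester F6. LiCl in wet DMSO at 130–140 °C removes the ester, and DBU equilibrates any cis isomer to the more stable trans lactone 34.

Further compounds
F1 | step 8 | (4S)-4-benzyl-3-{(2R,3S)-2-[2-(benzyloxy)-5-bromo-3-methoxyphenyl]-3-[4-(benzyloxy)-3-methoxyphenyl]-3-(trimethylsilyloxy)propanoyl}oxazolidin-2-one | COc1cc(Br)cc([C@@H](C(=O)N2[C@@H](Cc3ccccc3)COC2=O)[C@H](O[Si](C)(C)C)c2ccc(OCc3ccccc3)c(OC)c2)c1OCc1ccccc1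
F2 | step 8 | (4S)-4-benzyl-3-{(2R,3S)-2-[2-(benzyloxy)-5-bromo-3-methoxyphenyl]-3-[4-(benzyloxy)-3-methoxyphenyl]-3-hydroxypropanoyl}oxazolidin-2-one | COc1cc(Br)cc([C@@H](C(=O)N2[C@@H](Cc3ccccc3)COC2=O)[C@H](O)c2ccc(OCc3ccccc3)c(OC)c2)c1OCc1ccccc1
F3 | step 12 | 4-(benzyloxy)-3-[(4S,5S)-4-(4-(benzyloxy)-3-methoxyphenyl)-2,2-dimethyl-1,3-dioxan-5-yl]-5-methoxybenzaldehyde | COc1cc([C@H]2OC(C)(C)OC[C@@H]2c2cc(C=O)cc(OC)c2OCc2ccccc2)ccc1OCc1ccccc1
F4 | step 12 | (E)-4-(ring B aryl)-3-(methoxycarbonyl)but-3-enoic acid | COc1cc([C@H]2OC(C)(C)OC[C@@H]2c2cc(/C=C(/C(=O)OC)CC(=O)O)cc(OC)c2OCc2ccccc2)ccc1OCc1ccccc1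
F5 | step 12 | (S)-3-(methoxycarbonyl)-4-(ring B aryl)butanoic acid | COc1cc([C@H]2OC(C)(C)OC[C@@H]2c2cc(C[C@@H](CC(=O)O)C(=O)OC)cc(OC)c2OCc2ccccc2)ccc1OCc1ccccc1
F6 | step 20 | ethyl 3-(ring C benzyl)-4-(ring B benzyl)-2-oxotetrahydrofuran-3-carboxylate, benzyl groups trans | COc1cc([C@H]2OC(C)(C)OC[C@@H]2c2cc(C[C@@H]3COC(=O)[C@@]3(C(=O)OCC)Cc3cc(OC)c(OCc4ccccc4)c([C@@H]4COC(C)(C)O[C@@H]4c4ccc(OCc5ccccc5)c(OC)c4)c3)cc(OC)c2OCc2ccccc2)ccc1OCc1ccccc1
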